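## Analysis of the target

Compound 18 (CNP0264591.0) consists of three fully substituted benzene rings joined by two CH2 bridges. It has no stereocentre and a mirror plane runs through C1 and C4 of the central ring. The central ring is a 2,4,6-trihydroxybutyrophenone whose C3 and C5 each carry an arylmethyl group. Each outer ring is an aspidinol unit (2,6-dihydroxy-4-methoxy-3-methylbutyrophenone) attached through its C5, so its methoxy group is para to the ketone and its methyl group sits between a hydroxyl and the methoxy group. Seven free phenols make the compound oxidisable in base, and methylene bridges between free phloroglucinol rings can be redistributed by acid or hot alkali. The last steps must therefore be mild and close to neutral. The difficulty is regiochemical: no ring has a free position, so every substituent must be placed unambiguously and not by a late selective substitution. The strategy rests on the central ring. Its butanoyl-bearing C1, its oxygenated C2, C4 and C6 and its carbon-substituted C3 and C5 are the folded form of a 3,5,7-trioxodecanoate. Chain numbering used throughout: C1 is the ester carbon and C7 the ketone carbon carrying the propyl group. Ring C2 is chain C1, ring C3 and C5 are chain C2 and C4 (each carrying a CH2-aryl group), ring C1 is chain C6, and the butanoyl carbonyl is chain C7.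

## Retrosynthetic reasoning

18 to 17. The four benzyl ethers on the outer rings are removed last. No skeletal bond is cut. Hydrogenolysis is neutral, so the free polyphenol never meets acid or base and the bridges cannot scramble.

17 to 16. The central ring is opened at the bond between its butanoyl-bearing carbon and the neighbouring carbinol carbon (chain C6 to C1). This bond is chosen over the two CH2–aryl bonds because the open chain 16 already holds both arylmethyl groups on defined carbons (C2 and C4). Regiochemistry of the central ring is thereby fixed before the ring exists. The forward reaction is a Claisen ring closure of C6 onto the ester, followed by enolisation to the aromatic ring.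

16 to 15. The C7 ketone is masked as a dioxolane. With C7 masked, C6 is not doubly activated, so C2 and C4 are the only strongly acidic carbons when the arylmethyl groups are introduced.

15 to 13 and two molecules of 9. Both C–CH2Ar bonds are cut. The forward reaction is alkylation of the dianion of 13, first at C2 and then at C4, with the benzylic bromide 9. Both outer rings arrive in one operation from one fragment. The enolisable aryl ketones of 9 meet only a base too weak to enolise them. Extending an already bis-arylmethylated keto diester with a simple ketone enolate was put aside. Such a diester is by far the stronger carbon acid and would quench the enolate, its two ester groups could not be told apart, and the outer-ring ketones would be exposed to strong base.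

13 to 11 and 12. The C4–C5 bond is cut. The γ-carbon of the dianion of 12 is acylated by the ester of 11, which has no doubly activated hydrogen. This is the only strong-base step on the chain and it is done before any aryl ketone is present.

11 to 10. The ketal is removed retrosynthetically, leading to the commercial keto ester 10.

9 to 8 to 7. The bromide comes from the benzylic alcohol 8, and 8 from the aldehyde 7. The bromide is made last and used at once because a 2,4,6-trialkoxybenzyl bromide ionises easily.

7 to 6 to 4. The two benzyl ethers are removed, then the ring–CHO bond is cut. Compound 4 has a single free ring position, so formylation needs no selectivity. Formylating before benzylating also blocks C-benzylation on the ring.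

4 to 3 to 1 and 2. The methyl ether is cut at the hydroxyl para to the ketone, then the aryl–acyl bond is cut. The two free positions of 1 are equivalent, so the acylation has one possible mono-product.

## Alternatives that were turned down

Alternative 1: Both outer rings are disconnected at once. In each ring the cuts are the bond from the bridge-bearing carbon to the carbon that ends up O-ethylated, and the bond from the acyl-bearing carbon to the adjacent carbinol carbon. This leads back to the bis-diene A2 (two silyl ketene acetal diene arms on a tris(benzyloxy)benzene) and two molecules of the alkynone A3. In the forward step each diene would add through its remote terminus to the ethoxy-bearing alkyne carbon, the acetal carbon would close onto the acyl-bearing carbon, and elimination would aromatise to A1.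
- For: it is convergent, the ketone and its ortho hydroxyl appear together with defined regiochemistry, and no ionisable benzylic bromide such as 9 is needed. On that last point it is stronger than the chosen route.
- Against: the attacking diene terminus already carries the CH2-aryl group and must add to the β-carbon of a β-alkoxy ynone. That is a weak acceptor, and addition–elimination with loss of the ethoxy group is the more usual outcome. The reaction must succeed twice on one molecule.
- Against: A1 is not at the target's substitution pattern. Each outer ring has an ethyl ether where a hydroxyl is needed, to be cleaved beside a methyl ether that must stay. The central ring still lacks its butanoyl group, so a Friedel–Crafts acylation would follow under the Lewis-acid conditions that redistribute methylene bridges.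
- Comparison: the chosen route builds one ring and not two, reaches the outer-ring pattern in three classical steps from 1, and carries the central butanoyl group inside the chain.

Alternative 2: The central ring is disconnected at its aryl–carbonyl bond and the adjacent aryl–oxygen bond. This leads back to the ortho-silyl aryl triflate A5 and butanoic acid A6. In the forward step desilylation would generate the aryne, the carboxylate oxygen would add at the aryne carbon next to the arylmethyl arm, and the resulting aryl anion would take the acyl group from oxygen to give A4.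
- For: the regiochemistry is predictable, because the flanking benzyloxy group directs the nucleophile to the remote aryne carbon. The trimer skeleton can be assembled beforehand by ordinary C-benzylation. On convergence it is as strong as the chosen route.
- Against: A5 is a hexasubstituted benzene with vicinal silyl and triflate groups between an arylmethyl and a benzyloxy group. Making it requires the same differentiation of the central ring that the target itself poses.
- Against: the aryl anion formed after O-addition can simply be protonated by A6 to give an aryl ester with no C–C bond. Acyl transfer must win at a carbanion flanked on both sides, and the benzylic CH2 next to the aryne invites ene-type side reactions.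
- Comparison: the chosen key step uses a cheap base, passes through no high-energy intermediate and has aromatisation as its sink. The step count of Alternative 2 is expected to be clearly higher.

Alternative 3: Each outer ring is disconnected at the bond between its butanoyl-bearing carbon and the carbinol carbon next to the bridge. This leads back to the bis(triketo ester) A8 on a tri-O-benzylated butanoylphloroglucinol core. In the forward step base would fold both arms by Claisen closure to A7.
- For: the reaction type is the same well-precedented one, so on precedent it is as strong as the chosen route. The central ring comes from a simple aromatic and the synthesis is two-directional.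
- Against: two foldings must succeed on one molecule, which doubles the exposure to enol-lactone formation and retro-Claisen cleavage. Each chain needs a C-methyl group at C4 in addition to the link at C2.
- Against: A7 has six free outer-ring hydroxyls. Exactly the two para to the ketones, each flanked by a methyl group and a bridge, would have to be methylated late on a sensitive bridged polyphenol.
- Comparison: the chosen route sets the methyl ether on the simple compound 3 at the start and needs only one folding.

Key step: step 11

Remark on the chemistry: the polycarbonyl compounds 13–16 are drawn as all-keto forms but will be tautomer mixtures. The stereocentres at C2 and C4 in 14–16 are not controlled, because both carbons become aromatic in step 11.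

## Route

Step 1
Reactants: 1 2-methylbenzene-1,3,5-triol (2-methylphloroglucinol); 2 butanoyl chloride
Product: 3 1-(2,4,6-trihydroxy-3-methylphenyl)butan-1-one
Conditions: AlCl3 (3.5 equiv), PhNO2/CH2Cl2, 0 °C → 50 °C; then ice/aq. HCl
Reagents that add atoms: none
Why: Friedel–Crafts C-acylation of a phloroglucinol; the two free ring positions of 1 are equivalent, the first acyl group deactivates the ring against a second one, and any aryl ester formed first should rearrange (Fries) under the same conditions.

Step 2
Reactants: 3 1-(2,4,6-trihydroxy-3-methylphenyl)butan-1-one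
Product: 4 1-(2,6-dihydroxy-4-methoxy-3-methylphenyl)butan-1-one (aspidinol)
Conditions: Me2SO4 (1.0 equiv), K2CO3 (1.1 equiv), acetone, rt
Reagents that add atoms: dimethyl sulfate, COS(=O)(=O)OC
Why: Williamson O-methylation; the hydroxyl para to the ketone is the most acidic and the least hindered, while both ortho hydroxyls flank the carbonyl group and are held by hydrogen bonding, so one equivalent of weak base and electrophile should react at the para oxygen.

Step 3
Reactants: 4 1-(2,6-dihydroxy-4-methoxy-3-methylphenyl)butan-1-one
Product: 6 3-butanoyl-2,4-dihydroxy-6-methoxy-5-methylbenzaldehyde, via aryl iminium chloride 5 (not isolated)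
Conditions: POCl3 (1.3 equiv), DMF (3 equiv), EtOAc, 0 °C → rt; then H2O, 50 °C
Reagents that add atoms: N,N-dimethylformamide, CN(C)C=O; water, O
Why: Vilsmeier–Haack formylation at the only free ring position, which is ortho or para to three oxygen donors; low temperature and near-stoichiometric reagent should keep the side-chain ketone (chromone formation) out of the reaction.

Step 4
Reactants: 6 3-butanoyl-2,4-dihydroxy-6-methoxy-5-methylbenzaldehyde
Product: 7 2,4-bis(benzyloxy)-3-butanoyl-6-methoxy-5-methylbenzaldehyde
Conditions: BnBr (2.6 equiv), K2CO3 (3 equiv), DMF, 60 °C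
Reagents that add atoms: benzyl bromide, BrCc1ccccc1
Why: Williamson O-benzylation of both chelated phenols in a dipolar aprotic solvent; the ring is fully substituted, so C-benzylation on the ring would have to dearomatise and is disfavoured.

Step 5
Reactants: 7 2,4-bis(benzyloxy)-3-butanoyl-6-methoxy-5-methylbenzaldehyde
Product: 8 1-[2,6-bis(benzyloxy)-3-(hydroxymethyl)-4-methoxy-5-methylphenyl]butan-1-one
Conditions: NaBH4 (0.5 equiv), THF/MeOH, −10 → 0 °C
Reagents that add atoms: none
Why: Chemoselective hydride reduction; the aldehyde is far more electrophilic than the di-ortho-substituted aryl ketone, whose carbonyl is twisted out of the ring plane and shielded by two benzyloxy groups.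

Step 6
Reactants: 8 1-[2,6-bis(benzyloxy)-3-(hydroxymethyl)-4-methoxy-5-methylphenyl]butan-1-one
Product: 9 1-[2,6-bis(benzyloxy)-3-(bromomethyl)-4-methoxy-5-methylphenyl]butan-1-one
Conditions: CBr4 (1.2 equiv), PPh3 (1.2 equiv), CH2Cl2, 0 °C; crude product used at once
Reagents that add atoms: tetrabromomethane, BrC(Br)(Br)Br
Why: Appel bromination under neutral conditions; the 2,4,6-trialkoxybenzyl bromide ionises easily, but its ring has no free position for self-alkylation, so it should survive short handling without nucleophilic solvents.

Step 7
Reactants: 10 methyl 3-oxohexanoate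
Product: 11 methyl 2-(2-propyl-1,3-dioxolan-2-yl)acetate
Conditions: HOCH2CH2OH (3 equiv), p-TsOH·H2O (cat.), toluene, reflux, Dean–Stark
Reagents that add atoms: ethane-1,2-diol, OCCO
Why: Acid-catalysed ketalisation of the ketone of a β-keto ester with azeotropic removal of water; the ester is untouched, and the ketal removes the double activation of the carbon that becomes C6.

Step 8
Reactants: 11 methyl 2-(2-propyl-1,3-dioxolan-2-yl)acetate; 12 methyl 3-oxobutanoate (methyl acetoacetate)
Product: 13 methyl 3,5-dioxo-6-(2-propyl-1,3-dioxolan-2-yl)hexanoate
Conditions: 12 (2.2 equiv), NaH (2.2 equiv), THF, 0 °C; n-BuLi (2.2 equiv), 0 °C; 11 (1.0 equiv), −78 → 0 °C; AcOH quench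
Reagents that add atoms: none
Why: Claisen acylation of the acetoacetate dianion (Weiler dianion) at its γ-carbon by the ester of 11; the second equivalent of dianion removes the acidic C4–H of the product, which protects the new diketone from further attack.

Step 9
Reactants: 13 methyl 3,5-dioxo-6-(2-propyl-1,3-dioxolan-2-yl)hexanoate; 9 1-[2,6-bis(benzyloxy)-3-(bromomethyl)-4-methoxy-5-methylphenyl]butan-1-one (2.1 equiv in all)
Product: 15 methyl 2,4-bis{[2,4-bis(benzyloxy)-3-butanoyl-6-methoxy-5-methylphenyl]methyl}-3,5-dioxo-6-(2-propyl-1,3-dioxolan-2-yl)hexanoate (diastereomer/tautomer mixture), via C2-monoalkylated lithium diketonate 14 (not isolated)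
Conditions: LiN(i-Pr)2 (2.05 equiv), THF, −78 → 0 °C; 9 (1.0 equiv), −78 → 0 °C; then 9 (1.1 equiv), DMPU, 0 °C → rt; AcOH quench
Reagents that add atoms: none
Why: Polyanion alkylation: the dianion of a 3,5-diketo ester (C4 and C2 ionised) reacts at C2, its last-formed and most basic carbanion, and the remaining diketonate is then C-benzylated at C4 on warming with DMPU. C6 is not ionised because C7 is a ketal, and the C2 carbanion is too weak a base to enolise the aryl ketones of 9. The two new stereocentres form without control, which is harmless because both carbons become aromatic in step 11.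

Step 10
Reactants: 15 methyl 2,4-bis{[2,4-bis(benzyloxy)-3-butanoyl-6-methoxy-5-methylphenyl]methyl}-3,5-dioxo-6-(2-propyl-1,3-dioxolan-2-yl)hexanoate
Product: 16 methyl 2,4-bis{[2,4-bis(benzyloxy)-3-butanoyl-6-methoxy-5-methylphenyl]methyl}-3,5,7-trioxodecanoate (diastereomer/tautomer mixture)
Conditions: 1 M aq. HCl/THF (1:4), 0 °C → rt
Reagents that add atoms: water, O
Why: Acid hydrolysis of a 1,3-dioxolane; β-keto ketals hydrolyse readily, and cold dilute aqueous acid is expected to be too mild for cyclodehydration of the triketone or for cleavage of the benzyl ethers.

Step 11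
Reactants: 16 methyl 2,4-bis{[2,4-bis(benzyloxy)-3-butanoyl-6-methoxy-5-methylphenyl]methyl}-3,5,7-trioxodecanoate
Product: 17 1-[3,5-bis({[2,4-bis(benzyloxy)-3-butanoyl-6-methoxy-5-methylphenyl]methyl})-2,4,6-trihydroxyphenyl]butan-1-one
Conditions: NaOMe (4 equiv), MeOH/THF (3:1), Ar, 0 → 40 °C; then cold 1 M aq. HCl
Reagents that add atoms: none
Why: This is an intramolecular Claisen (Dieckmann-type) condensation, the laboratory counterpart of polyketide folding and a known way from 3,5,7-triketo esters to acylphloroglucinols. Methoxide ionises the two doubly activated positions C6 and C4, the C6 enolate attacks the ester carbon C1, methoxide leaves, and the resulting 2-acylcyclohexane-1,3,5-trione tautomerises to the aromatic ring, which is held as its phenoxide and makes the closure irreversible. The ring closes in a 6-(enolexo)-exo-trig mode. No stereocentre is formed, and the two stereocentres of 16 (C2 and C4) become sp2 carbons, so the diastereomer mixture converges. The step needs C-acylation at C1 to win over aldol closure of C2 onto C7, over O-acylation to a 4-hydroxy-2-pyrone and over retro-Claisen cleavage. With excess methoxide C7 lies inside the C5–C7 enolate and is a poor electrophile, C2 is tertiary, hindered and the least acidic of the three positions, and an aldol adduct at C2 would hold a quaternary carbon that cannot aromatise (at most it could dehydrate slowly to a cross-conjugated dienone). Enol-lactone formation is expected to be reversible in methanolic methoxide, and the ionised diketone units are protected against attack by methoxide. The outer-ring ketones are hindered by two ortho benzyloxy groups and are not enolised by methoxide, so they take no part.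

Step 12
Reactants: 17 1-[3,5-bis({[2,4-bis(benzyloxy)-3-butanoyl-6-methoxy-5-methylphenyl]methyl})-2,4,6-trihydroxyphenyl]butan-1-one
Product: 18 1-{3,5-bis[(3-butanoyl-2,4-dihydroxy-6-methoxy-5-methylphenyl)methyl]-2,4,6-trihydroxyphenyl}butan-1-one (target)
Conditions: H2 (1 atm), 10% Pd/C, EtOAc/MeOH, rt
Reagents that add atoms: none
Why: Hydrogenolysis of four aryl benzyl ethers under neutral conditions; the chelated aryl ketones and the diarylmethane C–C bonds should not be reduced at atmospheric pressure, and no acid or base is present that could redistribute the methylene bridges.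

## Compound list

1 | 2-methylbenzene-1,3,5-triol (2-methylphloroglucinol) | Cc1c(O)cc(O)cc1O | starting material
2 | butanoyl chloride | CCCC(=O)Cl | starting material
3 | 1-(2,4,6-trihydroxy-3-methylphenyl)butan-1-one | CCCC(=O)c1c(O)c(C)c(O)cc1O | intermediate
4 | 1-(2,6-dihydroxy-4-methoxy-3-methylphenyl)butan-1-one (aspidinol) | CCCC(=O)c1c(O)c(C)c(OC)cc1O | intermediate
5 | N-[(3-butanoyl-2,4-dihydroxy-6-methoxy-5-methylphenyl)methylidene]-N-methylmethanaminium chloride | CCCC(=O)c1c(O)c(C)c(OC)c(C=[N+](C)C)c1O.[Cl-] | intermediate (not isolated)
6 | 3-butanoyl-2,4-dihydroxy-6-methoxy-5-methylbenzaldehyde | CCCC(=O)c1c(O)c(C)c(OC)c(C=O)c1O | intermediate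
7 | 2,4-bis(benzyloxy)-3-butanoyl-6-methoxy-5-methylbenzaldehyde | CCCC(=O)c1c(OCc2ccccc2)c(C)c(OC)c(C=O)c1OCc1ccccc1 | intermediate
8 | 1-[2,6-bis(benzyloxy)-3-(hydroxymethyl)-4-methoxy-5-methylphenyl]butan-1-one | CCCC(=O)c1c(OCc2ccccc2)c(C)c(OC)c(CO)c1OCc1ccccc1 | intermediate
9 | 1-[2,6-bis(benzyloxy)-3-(bromomethyl)-4-methoxy-5-methylphenyl]butan-1-one | CCCC(=O)c1c(OCc2ccccc2)c(C)c(OC)c(CBr)c1OCc1ccccc1 | intermediate
10 | methyl 3-oxohexanoate | CCCC(=O)CC(=O)OC | starting material
11 | methyl 2-(2-propyl-1,3-dioxolan-2-yl)acetate | CCCC1(CC(=O)OC)OCCO1 | intermediate
12 | methyl 3-oxobutanoate (methyl acetoacetate) | CC(=O)CC(=O)OC | starting material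
13 | methyl 3,5-dioxo-6-(2-propyl-1,3-dioxolan-2-yl)hexanoate | CCCC1(CC(=O)CC(=O)CC(=O)OC)OCCO1 | intermediate
14 | methyl 2-{[2,4-bis(benzyloxy)-3-butanoyl-6-methoxy-5-methylphenyl]methyl}-3,5-dioxo-6-(2-propyl-1,3-dioxolan-2-yl)hexanoate (racemic; present as its lithium enolate, drawn neutral) | CCCC1(CC(=O)CC(=O)C(Cc2c(OCc3ccccc3)c(C(=O)CCC)c(OCc3ccccc3)c(C)c2OC)C(=O)OC)OCCO1 | intermediate (not isolated)
15 | methyl 2,4-bis{[2,4-bis(benzyloxy)-3-butanoyl-6-methoxy-5-methylphenyl]methyl}-3,5-dioxo-6-(2-propyl-1,3-dioxolan-2-yl)hexanoate (mixture of diastereomers) | CCCC1(CC(=O)C(Cc2c(OCc3ccccc3)c(C(=O)CCC)c(OCc3ccccc3)c(C)c2OC)C(=O)C(Cc2c(OCc3ccccc3)c(C(=O)CCC)c(OCc3ccccc3)c(C)c2OC)C(=O)OC)OCCO1 | intermediate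
16 | methyl 2,4-bis{[2,4-bis(benzyloxy)-3-butanoyl-6-methoxy-5-methylphenyl]methyl}-3,5,7-trioxodecanoate (mixture of diastereomers and tautomers) | COC(=O)C(Cc1c(OCc2ccccc2)c(C(=O)CCC)c(OCc2ccccc2)c(C)c1OC)C(=O)C(Cc1c(OCc2ccccc2)c(C(=O)CCC)c(OCc2ccccc2)c(C)c1OC)C(=O)CC(=O)CCC | intermediate
17 | 1-[3,5-bis({[2,4-bis(benzyloxy)-3-butanoyl-6-methoxy-5-methylphenyl]methyl})-2,4,6-trihydroxyphenyl]butan-1-one | CCCC(=O)c1c(O)c(Cc2c(OCc3ccccc3)c(C(=O)CCC)c(OCc3ccccc3)c(C)c2OC)c(O)c(Cc2c(OCc3ccccc3)c(C(=O)CCC)c(OCc3ccccc3)c(C)c2OC)c1O | intermediate
18 | 1-{3,5-bis[(3-butanoyl-2,4-dihydroxy-6-methoxy-5-methylphenyl)methyl]-2,4,6-trihydroxyphenyl}butan-1-one | CCCC(=O)c1c(O)c(Cc2c(O)c(C(=O)CCC)c(O)c(C)c2OC)c(O)c(Cc2c(O)c(C(=O)CCC)c(O)c(C)c2OC)c1O | target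

## Step count and least certain steps

Total step count: 12. Longest linear sequence: 10 steps (steps 1–6 and 9–12, from 1). The chain fragment 13 is made in two steps (7 and 8) and joins at step 9.

Step 11 (key step). The most likely failure is that C-acylation at C1 is outrun by enol-lactone closure or by retro-Claisen cleavage of the chain, because the ester carbon sits next to a tertiary, heavily substituted C2. Aldol closure with slow dehydration to a non-aromatic dienone is a further drain. Fallback: the central ring is taken as a preformed aromatic. Commercial 1-(2,4,6-trihydroxyphenyl)butan-1-one F1 would be C-benzylated twice at its two free ring positions by the benzylic alcohol 8 (2 equiv) under catalytic Sc(OTf)3 in MeNO2/CH2Cl2. This is a Friedel–Crafts alkylation by an easily ionised trialkoxybenzyl alcohol. The fallback sets out from 8 and returns to the route at 17.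

Step 9. The double alkylation can lose regiocontrol by a second alkylation at C2, by O-alkylation of the diketonate, or by a sluggish second stage in the one-pot regime. Fallback: the order of bond formation is reversed and the intermediate is isolated. Compound 13 would be alkylated first at its most acidic carbon C4 as the monoanion (K2CO3, acetone, 9). This gives methyl 4-{[2,4-bis(benzyloxy)-3-butanoyl-6-methoxy-5-methylphenyl]methyl}-3,5-dioxo-6-(2-propyl-1,3-dioxolan-2-yl)hexanoate F2. After purification, F2 would be alkylated at C2 through its dianion (LiN(i-Pr)2, 2 equiv, then 9). C4–H and C2–H of F2 are both more acidic than the α-hydrogens of the aryl ketone. The fallback sets out from 13 and 9 and returns at 15.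

Step 10. Acid may trigger cyclodehydration: the C3 enol oxygen can trap the oxocarbenium ion at C7 and lead to a 4-pyranone, or the enol can lactonise onto the ester. Fallback: no ketal and no acid. Commercial methyl 3,5-dioxohexanoate F3 would be alkylated at C2 and C4 with 9 as in step 9. This gives methyl 2,4-bis{[2,4-bis(benzyloxy)-3-butanoyl-6-methoxy-5-methylphenyl]methyl}-3,5-dioxohexanoate F4. Its polyanion (LiN(i-Pr)2, about 5 equiv, which also enolises both aryl ketones) would be acylated at the terminal, most basic carbanion C6 with N-methoxy-N-methylbutanamide. The fallback sets out from 9 and returns at 16. Its price is strong base in the presence of the outer-ring ketones.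

Step 8. Proton transfer from the α-CH2 of 11 to the dianion, followed by β-elimination that opens the dioxolane, may compete with acylation. Fallback: aldol addition and oxidation in place of acylation. Ester 11 would be reduced with i-Bu2AlH at −78 °C to 2-(2-propyl-1,3-dioxolan-2-yl)acetaldehyde F5. The dianion of 12 would add to F5 to give methyl 5-hydroxy-3-oxo-6-(2-propyl-1,3-dioxolan-2-yl)hexanoate F6 (racemic). Dess–Martin oxidation of F6 would then give 13. The fallback sets out from 11 and returns at 13.

Step 2. Site selectivity may be lost through methylation of an ortho hydroxyl, double methylation, or C-methylation at the free ring position. Fallback: 3 would be O-methylated exhaustively (excess Me2SO4, K2CO3, acetone, reflux) to 1-(2,4,6-trimethoxy-3-methylphenyl)butan-1-one F7. The two methyl ethers ortho to the ketone would then be cleaved under chelation control with BCl3 in CH2Cl2, leaving the para methyl ether. The fallback sets out from 3 and returns at 4.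

## Further compounds

F1 | step 11 | 1-(2,4,6-trihydroxyphenyl)butan-1-one | CCCC(=O)c1c(O)cc(O)cc1O
F2 | step 9 | methyl 4-{[2,4-bis(benzyloxy)-3-butanoyl-6-methoxy-5-methylphenyl]methyl}-3,5-dioxo-6-(2-propyl-1,3-dioxolan-2-yl)hexanoate (racemic) | CCCC1(CC(=O)C(Cc2c(OCc3ccccc3)c(C(=O)CCC)c(OCc3ccccc3)c(C)c2OC)C(=O)CC(=O)OC)OCCO1
F3 | step 10 | methyl 3,5-dioxohexanoate | COC(=O)CC(=O)CC(C)=O
F4 | step 10 | methyl 2,4-bis{[2,4-bis(benzyloxy)-3-butanoyl-6-methoxy-5-methylphenyl]methyl}-3,5-dioxohexanoate (mixture of diastereomers) | COC(=O)C(Cc1c(OCc2ccccc2)c(C(=O)CCC)c(OCc2ccccc2)c(C)c1OC)C(=O)C(Cc1c(OCc2ccccc2)c(C(=O)CCC)c(OCc2ccccc2)c(C)c1OC)C(C)=O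
F5 | step 8 | 2-(2-propyl-1,3-dioxolan-2-yl)acetaldehyde | CCCC1(CC=O)OCCO1
F6 | step 8 | methyl 5-hydroxy-3-oxo-6-(2-propyl-1,3-dioxolan-2-yl)hexanoate (racemic) | CCCC1(CC(O)CC(=O)CC(=O)OC)OCCO1
F7 | step 2 | 1-(2,4,6-trimethoxy-3-methylphenyl)butan-1-one | CCCC(=O)c1c(OC)c(C)c(OC)cc1OC
A1 | alternative 1 | 1,3,5-tris(benzyloxy)-2,4-bis[(3-butanoyl-2-ethoxy-4-hydroxy-6-methoxy-5-methylphenyl)methyl]benzene | O(Cc1ccccc1)c1cc(OCc2ccccc2)c(Cc2c(OCC)c(C(=O)CCC)c(O)c(C)c2OC)c(OCc2ccccc2)c1Cc1c(OCC)c(C(=O)CCC)c(O)c(C)c1OC
A2 | alternative 1 | 1,3,5-tris(benzyloxy)-2,4-bis{3,5-dimethoxy-4-methyl-5-[(trimethylsilyl)oxy]penta-2,4-dien-1-yl}benzene (double-bond geometry not specified) | O(Cc1ccccc1)c1cc(OCc2ccccc2)c(CC=C(OC)C(C)=C(OC)O[Si](C)(C)C)c(OCc2ccccc2)c1CC=C(OC)C(C)=C(OC)O[Si](C)(C)C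
A3 | alternative 1 | 1-ethoxyhex-1-yn-3-one | CCCC(=O)C#COCC
A4 | alternative 2 | 1-[2,4-bis(benzyloxy)-3,5-bis({[2,4-bis(benzyloxy)-3-butanoyl-6-methoxy-5-methylphenyl]methyl})-6-hydroxyphenyl]butan-1-one | CCCC(=O)c1c(O)c(Cc2c(OCc3ccccc3)c(C(=O)CCC)c(OCc3ccccc3)c(C)c2OC)c(OCc2ccccc2)c(Cc2c(OCc3ccccc3)c(C(=O)CCC)c(OCc3ccccc3)c(C)c2OC)c1OCc1ccccc1
A5 | alternative 2 | 3,5-bis(benzyloxy)-4,6-bis({[2,4-bis(benzyloxy)-3-butanoyl-6-methoxy-5-methylphenyl]methyl})-2-(trimethylsilyl)phenyl trifluoromethanesulfonate | C[Si](C)(C)c1c(OS(=O)(=O)C(F)(F)F)c(Cc2c(OCc3ccccc3)c(C(=O)CCC)c(OCc3ccccc3)c(C)c2OC)c(OCc2ccccc2)c(Cc2c(OCc3ccccc3)c(C(=O)CCC)c(OCc3ccccc3)c(C)c2OC)c1OCc1ccccc1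
A6 | alternative 2 | butanoic acid | CCCC(=O)O
A7 | alternative 3 | 1-{2,4,6-tris(benzyloxy)-3,5-bis[(3-butanoyl-2,4,6-trihydroxy-5-methylphenyl)methyl]phenyl}butan-1-one | CCCC(=O)c1c(OCc2ccccc2)c(Cc2c(O)c(C(=O)CCC)c(O)c(C)c2O)c(OCc2ccccc2)c(Cc2c(O)c(C(=O)CCC)c(O)c(C)c2O)c1OCc1ccccc1
A8 | alternative 3 | 1-{2,4,6-tris(benzyloxy)-3,5-bis[2-(methoxycarbonyl)-4-methyl-3,5,7-trioxodecyl]phenyl}butan-1-one (mixture of diastereomers) | CCCC(=O)c1c(OCc2ccccc2)c(CC(C(=O)OC)C(=O)C(C)C(=O)CC(=O)CCC)c(OCc2ccccc2)c(CC(C(=O)OC)C(=O)C(C)C(=O)CC(=O)CCC)c1OCc1ccccc1
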